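I decide to read each run by a single number: the share of the charged substrate standing as target at the top of the curve. The runs are these, and this is what is asked.

| setting | Saturday's | Monday's | Sunday's | flask |
|---|---|---|---|---|
| substrate | 0.050 M | 0.050 M | 0.025 M | 0.050 M |
| partner | 0.077 M | 0.12 M | 0.055 M | 0.0550 M |
| remark | run made earlier | run made earlier | run made earlier |  |
| time |  |  |  | 4.0 d |

- Saturday's (time / d: target / %): 0.208: 31; 0.333: 42; 0.500: 50; 0.833: 54; 1.25: 50; 2.08: 39; 3.00: 31
- Monday's (time / d: target / %): 0.208: 40; 0.333: 54; 0.500: 65; 0.833: 64; 1.25: 59; 2.08: 46; 3.00: 36
- Sunday's (time / d: target / %): 0.208: 27; 0.417: 48; 0.833: 55; 1.67: 47; 3.00: 36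

(each reading ± 1.5 percentage points)

- when, up to 4.0 d, the flask holds most target
- the amount of target, in percent of the substrate charged, at that time

My rule is that the top fraction equals c(partner) divided by c(partner) plus K, where K is the capture charge, a selectivity factor written as a concentration. Saturday's highest reading gives K as 0.0656 M and Monday's gives 0.0646 M, which agree, so I carry their mean, 0.0651 M. Sunday's run, with less substrate, reads lower than this mean, at 0.0450 M, so I hold K to a substrate charge of 0.050 M.

For the flask, my top is therefore 45.8%. I draw its curve as Saturday's, scaled by 0.848. It climbs steeply to about 26.3% at 0.208 d and bends over to its top near 0.833 d, where Saturday's and Sunday's highest readings stand. It then falls with the half-life read from Saturday's last two readings, 2.78 d, to about 20.5% at 4.0 d.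

The forecast says 47% at 1.05 d, with the top “later and lower than Saturday's”. Its height lies near mine, but its time is later than mine.

The flask tops out at 0.850 d with 42.5%.

    substrate → intermediate (k = 0.00570 /min)
    partner + intermediate → target (k = 0.0510 /M/min)
    2 intermediate → homo product (k = 0.0740 /M/min)
    target → over-reaction product (k = 1.90 × 10⁻⁴ /min)

By 0.400 d substrate, passing into intermediate with a half-life of 0.084 d, is down to 3.75%, and the flask holds 36.0% target and 38.7% homo product. After the top, target goes on passing into over-reaction product with a half-life of 2.5 d, leaving 20.3% at 4.00 d. Read back from this flask, K is 0.0743 M. For a further flask with 0.22 M of partner, my K gives 77.2%, and that flask reaches 78.7%.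

(The data come from a simulation with made-up constants, noise included.)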